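**Plan**

- Retrosynthetic cuts: the four aryl O–CH3 bonds come off last. In the genistein half the pyranone is cut at C2 (one carbon from DMF) and at the C4–C4a acyl bond (to 4-methoxyphenylacetic acid). In the daidzein half it is cut at O1–C2, at C3–C1' (made by a 1,2-aryl shift) and at the chalcone C=C (aldol with paeonol). Ring B is cut at C1'–C2' and C5'–C6'.
- Enabling feature: ring B of the daidzein half carries O-4' para to the carbon substituent on C1' and ring A of the genistein half on C3'. C2'–C5' therefore map onto a 3-aryl-2-siloxybuta-1,3-diene and C1'/C6' onto methyl propiolate, and the hindered biaryl bond is carried in as the aryl–diene bond.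
- Forward order: genistein ring A is bought as 5-methoxyresorcinol and carried as its bis-MOM ether (MOM directs the metalation between the two oxygens). Ring B is closed onto it by Diels–Alder reaction and dehydrogenation. The daidzein pyranone follows (chalcone, oxidative aryl shift, acid closure), then the genistein pyranone (C-acylation, formylative closure), then global demethylation.
- Stereochemistry: the target has no stereocentre. The only stereo-element on the way is the E double bond of the chalcone, set thermodynamically and consumed in the next step.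

Key step: step 6

Assumption: the target is drawn without stereodescriptors, and the biaryl axis (flanked by OH, OH and the pyranone oxygen) is taken as freely rotating, so no axial configuration is set.

**Route**

Step 1
Reactants: 1 5-methoxyresorcinol
Product: 2 1-methoxy-3,5-bis(methoxymethoxy)benzene
Conditions: NaH, MOMCl, DMF, 0 °C to rt
Reagents that add atoms: chloromethyl methyl ether (MOMCl), COCCl
Why: Williamson-type O-alkylation of the bis-phenoxide should install two acid-labile, strongly ortho-directing acetal ethers while the methyl ether keeps the third oxygen distinct for the later chromone closure.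

Step 2
Reactants: 2 1-methoxy-3,5-bis(methoxymethoxy)benzene
Product: 4 2-allyl-5-methoxy-1,3-bis(methoxymethoxy)benzene, via aryllithium 3 (not isolated)
Conditions: n-BuLi, THF, 0 °C; then CuI (10 mol%), allyl bromide, −78 °C to rt
Reagents that add atoms: allyl bromide, C=CCBr
Why: directed ortho-metalation should take place at the C–H flanked by both MOM ethers, the only site chelated by two acetal oxygens and so favoured over the sites next to the methyl ether, and the aryllithium is then allylated under CuI catalysis.

Step 3
Reactants: 4 2-allyl-5-methoxy-1,3-bis(methoxymethoxy)benzene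
Product: 5 1-[4-methoxy-2,6-bis(methoxymethoxy)phenyl]propan-2-one
Conditions: PdCl2 (10 mol%), CuCl, O2 (1 atm), DMF/H2O (7:1), rt
Reagents that add atoms: water, O
Why: Tsuji–Wacker oxidation of the terminal alkene proceeds by Markovnikov hydroxypalladation and should give the methyl ketone under near-neutral conditions that leave the MOM ethers untouched.

Step 4
Reactants: 5 1-[4-methoxy-2,6-bis(methoxymethoxy)phenyl]propan-2-one
Product: 7 3-[4-methoxy-2,6-bis(methoxymethoxy)phenyl]but-3-en-2-one, via Mannich base 6 (not isolated)
Conditions: CH2(NMe2)2, Ac2O, DMF, 60 °C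
Reagents that add atoms: bis(dimethylamino)methane, CN(C)CN(C)C
Why: Mannich α-methylenation, in which the iminium ion generated in the flask should be captured by the more substituted enol at the more acidic benzylic carbon and the β-amino ketone then loses its amine after N-acylation to give the α-aryl enone, which is used without storage.

Step 5
Reactants: 7 3-[4-methoxy-2,6-bis(methoxymethoxy)phenyl]but-3-en-2-one
Product: 8 2-(tert-butyldimethylsiloxy)-3-[4-methoxy-2,6-bis(methoxymethoxy)phenyl]buta-1,3-diene
Conditions: TBSOTf, Et3N, CH2Cl2, 0 °C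
Reagents that add atoms: tert-butyldimethylsilyl trifluoromethanesulfonate (TBSOTf), CC(C)(C)[Si](C)(C)OS(=O)(=O)C(F)(F)F
Why: soft enolization and O-silylation of the methyl ketone with a silyl triflate and an amine base can only involve the methyl group, the sole enolizable position, and so should give the cross-conjugated 2-siloxydiene.

Step 6
Reactants: 8 2-(tert-butyldimethylsiloxy)-3-[4-methoxy-2,6-bis(methoxymethoxy)phenyl]buta-1,3-diene; 9 methyl propiolate
Product: 11 methyl 4-(tert-butyldimethylsiloxy)-3-[4-methoxy-2,6-bis(methoxymethoxy)phenyl]benzoate, via cyclohexa-1,4-diene adduct 10 (not isolated)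
Conditions: toluene, 120 °C (sealed tube); then DDQ, rt
Reagents that add atoms: none
Why: The electron-rich 2-siloxydiene 8 and the electron-poor alkyne 9 should combine in a concerted, asynchronous [4+2] cycloaddition (Diels–Alder reaction) that forms C1'–C2' and C5'–C6', and the resulting 1,4-cyclohexadiene 10 is then dehydrogenated by DDQ (hydride abstraction from a doubly allylic CH2, then proton loss) to the benzoate with the silyl ether intact. The closest known reaction type is the cycloaddition of 2-silyloxybuta-1,3-dienes to acetylenic esters followed by oxidative aromatization to para-oxygenated benzoates. Ring B is the only ring closed, and it closes by intermolecular [4+2] cycloaddition in which the four diene carbons become C2'–C5' and the two alkyne carbons become C1' and C6'. No stereocentre is created, since both sp3 carbons of 10 are CH2 groups that end as aromatic CH. The selectivity needed is regiochemical: the siloxy group makes the neighbouring diene terminus (future C5') the most nucleophilic carbon, which bonds to the β-carbon of the propiolate and so places the ester para to oxygen, while the aryl group, twisted out of the diene plane by its two ortho MOM ethers, has little opposing influence. The biaryl bond is carried in from the diene, so no coupling at the doubly ortho-substituted carbon is required.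

Step 7
Reactants: 11 methyl 4-(tert-butyldimethylsiloxy)-3-[4-methoxy-2,6-bis(methoxymethoxy)phenyl]benzoate
Product: 13 methyl 4-methoxy-3-[4-methoxy-2,6-bis(methoxymethoxy)phenyl]benzoate, via cesium phenoxide 12 (not isolated)
Conditions: CsF, MeI, DMF, rt
Reagents that add atoms: iodomethane, CI
Why: fluoride-induced cleavage of the aryl silyl ether gives a cesium phenoxide that should be O-methylated in the same flask (Williamson ether synthesis), giving a base-stable para-methoxy group that later helps the aryl shift.

Step 8
Reactants: 13 methyl 4-methoxy-3-[4-methoxy-2,6-bis(methoxymethoxy)phenyl]benzoate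
Product: 14 {4-methoxy-3-[4-methoxy-2,6-bis(methoxymethoxy)phenyl]phenyl}methanol
Conditions: LiAlH4, THF, 0 °C
Reagents that add atoms: none
Why: hydride reduction of the aryl ester to the benzylic alcohol is routine and leaves aryl methyl and MOM ethers untouched.

Step 9
Reactants: 14 {4-methoxy-3-[4-methoxy-2,6-bis(methoxymethoxy)phenyl]phenyl}methanol
Product: 15 4-methoxy-3-[4-methoxy-2,6-bis(methoxymethoxy)phenyl]benzaldehyde
Conditions: MnO2, CH2Cl2, rt
Reagents that add atoms: none
Why: MnO2 oxidation of an electron-rich benzylic alcohol should stop cleanly at the aldehyde under neutral conditions.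

Step 10
Reactants: 15 4-methoxy-3-[4-methoxy-2,6-bis(methoxymethoxy)phenyl]benzaldehyde; 16 paeonol
Product: 17 (E)-1-(2-hydroxy-4-methoxyphenyl)-3-{4-methoxy-3-[4-methoxy-2,6-bis(methoxymethoxy)phenyl]phenyl}prop-2-en-1-one
Conditions: KOH, EtOH/H2O, rt
Reagents that add atoms: none
Why: Claisen–Schmidt aldol condensation of the acetophenone enolate with the non-enolizable aldehyde, followed by E1cB dehydration, should give the thermodynamically favoured E chalcone, and all ether groups are stable to base.

Step 11
Reactants: 17 (E)-1-(2-hydroxy-4-methoxyphenyl)-3-{4-methoxy-3-[4-methoxy-2,6-bis(methoxymethoxy)phenyl]phenyl}prop-2-en-1-one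
Product: 19 3-[3-(2,6-dihydroxy-4-methoxyphenyl)-4-methoxyphenyl]-7-methoxy-4H-chromen-4-one, via dimethyl acetal 18 (not isolated)
Conditions: Tl(NO3)3·3H2O, MeOH/HC(OMe)3, rt; then HCl, MeOH, 60 °C
Reagents that add atoms: none
Why: oxidative rearrangement of a 2'-hydroxychalcone, in which oxythallation of the enone is followed by a 1,2-shift of the para-methoxy-activated ring B with loss of monovalent thallium to give the β-keto acetal, after which methanolic acid should close the pyranone through the 2'-hydroxyl and remove both MOM groups in the same operation.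

Step 12
Reactants: 19 3-[3-(2,6-dihydroxy-4-methoxyphenyl)-4-methoxyphenyl]-7-methoxy-4H-chromen-4-one; 20 4-methoxyphenylacetic acid
Product: 22 7-hydroxy-5-methoxy-3-(4-methoxyphenyl)-8-[2-methoxy-5-(7-methoxy-4-oxo-4H-chromen-3-yl)phenyl]-4H-chromen-4-one, via deoxybenzoin 21 (not isolated)
Conditions: BF3·OEt2, 85 °C; then DMF, MsCl, 70 °C
Reagents that add atoms: N,N-dimethylformamide, CN(C)C=O
Why: BF3-mediated Friedel–Crafts C-acylation of the resorcinol ring at either of its two equivalent free positions, followed by formylative cyclization with the Vilsmeier-type reagent from DMF and MsCl (the deoxybenzoin route to isoflavones), can only close through the hydroxyl next to the biaryl bond because the other ortho oxygen is methylated, so the aryl group should end on C8.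

Step 13
Reactants: 22 7-hydroxy-5-methoxy-3-(4-methoxyphenyl)-8-[2-methoxy-5-(7-methoxy-4-oxo-4H-chromen-3-yl)phenyl]-4H-chromen-4-one
Product: 23 5,7-dihydroxy-8-[2-hydroxy-5-(7-hydroxy-4-oxo-4H-chromen-3-yl)phenyl]-3-(4-hydroxyphenyl)-4H-chromen-4-one
Conditions: BBr3, CH2Cl2, −78 °C to rt; then MeOH, H2O
Reagents that add atoms: none
Why: Lewis-acid cleavage of the four aryl methyl ethers by BBr3 (SN2 attack of bromide on the boron-activated O-methyl groups) is standard for methoxyisoflavones and should release the pentaphenol without touching the pyranones.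

**Compound list**

1 | 5-methoxyresorcinol | COc1cc(O)cc(O)c1 | starting material
2 | 1-methoxy-3,5-bis(methoxymethoxy)benzene | COCOc1cc(OC)cc(OCOC)c1 | intermediate
3 | [4-methoxy-2,6-bis(methoxymethoxy)phenyl]lithium | [Li]c1c(OCOC)cc(OC)cc1OCOC | intermediate
4 | 2-allyl-5-methoxy-1,3-bis(methoxymethoxy)benzene | C=CCc1c(OCOC)cc(OC)cc1OCOC | intermediate
5 | 1-[4-methoxy-2,6-bis(methoxymethoxy)phenyl]propan-2-one | CC(=O)Cc1c(OCOC)cc(OC)cc1OCOC | intermediate
6 | racemic 4-(dimethylamino)-3-[4-methoxy-2,6-bis(methoxymethoxy)phenyl]butan-2-one | CC(=O)C(CN(C)C)c1c(OCOC)cc(OC)cc1OCOC | intermediate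
7 | 3-[4-methoxy-2,6-bis(methoxymethoxy)phenyl]but-3-en-2-one | CC(=O)C(=C)c1c(OCOC)cc(OC)cc1OCOC | intermediate
8 | 2-(tert-butyldimethylsiloxy)-3-[4-methoxy-2,6-bis(methoxymethoxy)phenyl]buta-1,3-diene | C=C(O[Si](C)(C)C(C)(C)C)C(=C)c1c(OCOC)cc(OC)cc1OCOC | intermediate
9 | methyl propiolate | C#CC(=O)OC | starting material
10 | methyl 4-(tert-butyldimethylsiloxy)-5-[4-methoxy-2,6-bis(methoxymethoxy)phenyl]cyclohexa-1,4-diene-1-carboxylate | COC(=O)C1=CCC(O[Si](C)(C)C(C)(C)C)=C(c2c(OCOC)cc(OC)cc2OCOC)C1 | intermediate
11 | methyl 4-(tert-butyldimethylsiloxy)-3-[4-methoxy-2,6-bis(methoxymethoxy)phenyl]benzoate | COC(=O)c1ccc(O[Si](C)(C)C(C)(C)C)c(-c2c(OCOC)cc(OC)cc2OCOC)c1 | intermediate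
12 | cesium 4-(methoxycarbonyl)-2-[4-methoxy-2,6-bis(methoxymethoxy)phenyl]phenoxide | COC(=O)c1ccc([O-])c(-c2c(OCOC)cc(OC)cc2OCOC)c1.[Cs+] | intermediate
13 | methyl 4-methoxy-3-[4-methoxy-2,6-bis(methoxymethoxy)phenyl]benzoate | COC(=O)c1ccc(OC)c(-c2c(OCOC)cc(OC)cc2OCOC)c1 | intermediate
14 | {4-methoxy-3-[4-methoxy-2,6-bis(methoxymethoxy)phenyl]phenyl}methanol | OCc1ccc(OC)c(-c2c(OCOC)cc(OC)cc2OCOC)c1 | intermediate
15 | 4-methoxy-3-[4-methoxy-2,6-bis(methoxymethoxy)phenyl]benzaldehyde | O=Cc1ccc(OC)c(-c2c(OCOC)cc(OC)cc2OCOC)c1 | intermediate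
16 | paeonol (1-(2-hydroxy-4-methoxyphenyl)ethan-1-one) | CC(=O)c1ccc(OC)cc1O | starting material
17 | (E)-1-(2-hydroxy-4-methoxyphenyl)-3-{4-methoxy-3-[4-methoxy-2,6-bis(methoxymethoxy)phenyl]phenyl}prop-2-en-1-one | COc1ccc(C(=O)/C=C/c2ccc(OC)c(-c3c(OCOC)cc(OC)cc3OCOC)c2)c(O)c1 | intermediate
18 | racemic 1-(2-hydroxy-4-methoxyphenyl)-3,3-dimethoxy-2-{4-methoxy-3-[4-methoxy-2,6-bis(methoxymethoxy)phenyl]phenyl}propan-1-one | COc1ccc(C(=O)C(C(OC)OC)c2ccc(OC)c(-c3c(OCOC)cc(OC)cc3OCOC)c2)c(O)c1 | intermediate
19 | 3-[3-(2,6-dihydroxy-4-methoxyphenyl)-4-methoxyphenyl]-7-methoxy-4H-chromen-4-one | COc1ccc2c(=O)c(-c3ccc(OC)c(-c4c(O)cc(OC)cc4O)c3)coc2c1 | intermediate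
20 | 4-methoxyphenylacetic acid | COc1ccc(CC(=O)O)cc1 | starting material
21 | 3-{3-[2,6-dihydroxy-4-methoxy-3-(4-methoxyphenylacetyl)phenyl]-4-methoxyphenyl}-7-methoxy-4H-chromen-4-one | COc1ccc2c(=O)c(-c3ccc(OC)c(-c4c(O)c(C(=O)Cc5ccc(OC)cc5)c(OC)cc4O)c3)coc2c1 | intermediate
22 | 7-hydroxy-5-methoxy-3-(4-methoxyphenyl)-8-[2-methoxy-5-(7-methoxy-4-oxo-4H-chromen-3-yl)phenyl]-4H-chromen-4-one | COc1ccc2c(=O)c(-c3ccc(OC)c(-c4c(O)cc(OC)c5c(=O)c(-c6ccc(OC)cc6)coc45)c3)coc2c1 | intermediate
23 | 5,7-dihydroxy-8-[2-hydroxy-5-(7-hydroxy-4-oxo-4H-chromen-3-yl)phenyl]-3-(4-hydroxyphenyl)-4H-chromen-4-one (CNP0500144.0) | O=c1c(-c2ccc(O)c(-c3c(O)cc(O)c4c(=O)c(-c5ccc(O)cc5)coc34)c2)coc2cc(O)ccc12 | target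

**Totals and risks**

Total step count: 13. Longest linear sequence: 13 steps (1 to 23); compounds 9, 16 and 20 enter as bought.

Steps most likely to fail:

1. Step 6. The cycloaddition may be slow because the aryl group, held perpendicular to the diene, screens both faces near the aryl-bearing diene carbon. Prolonged heating then favours polymerization or desilylation of the diene, and some loss of regiocontrol is possible. The fallback forms the biaryl bond by cross-coupling instead of building ring B. It sets out from 2, which is lithiated as in step 2; the aryllithium 3 is quenched with B(OMe)3 and hydrolysed with aqueous NH4Cl to [4-methoxy-2,6-bis(methoxymethoxy)phenyl]boronic acid F1. Suzuki–Miyaura coupling of F1 with commercial methyl 3-bromo-4-methoxybenzoate (Pd(OAc)2, SPhos, K3PO4, toluene/H2O, 90 °C) should give 13 directly, where the route is rejoined.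

2. Step 11. Tl(NO3)3 may attack the electron-rich trioxygenated ring (aromatic thallation or oxidation) in competition with oxythallation of the enone. The HNO3 liberated may also remove MOM groups early, so that freed phenols are oxidized, and closure to an aurone instead of aryl migration is a further diversion. The fallback uses a non-oxidative 1,2-shift through a chalcone epoxide and sets out from 15 and 16. Paeonol 16 is converted with NaH and MOMCl into 1-[4-methoxy-2-(methoxymethoxy)phenyl]ethan-1-one F2. Claisen–Schmidt condensation of F2 with aldehyde 15 (KOH, EtOH) should give the (E)-2'-(methoxymethoxy)chalcone F3, and Weitz–Scheffer epoxidation (H2O2, NaOH, MeOH/THF) the racemic trans-epoxy ketone F4. BF3·OEt2 in CH2Cl2 at low temperature should open the epoxide at the benzylic carbon and induce a 1,2-acyl shift to the 2-aryl-3-oxopropanal F5. Methanolic HCl then removes the three MOM groups and closes the pyranone to 19, where the route is rejoined.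

3. Step 4. The Mannich reaction may take place at the methyl group instead of at the hindered benzylic carbon, and the α-aryl enone may dimerize or add a second ketone molecule by Michael addition while it forms. The fallback fixes the connectivity of the enone by a carbonyl addition and sets out from 2. Compound 2 is lithiated as in step 2 and the aryllithium 3, after transmetalation with CeCl3, is added to commercial 3,3-dimethoxybutan-2-one to give 3,3-dimethoxy-2-[4-methoxy-2,6-bis(methoxymethoxy)phenyl]butan-2-ol F6. Dehydration with Burgess reagent, which can only give the 1,1-disubstituted alkene, should yield 2-(3,3-dimethoxybut-1-en-2-yl)-5-methoxy-1,3-bis(methoxymethoxy)benzene F7. Hydrolysis of the ketal with PPTS in wet acetone gives enone 7, where the route is rejoined.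

**Further compounds**

F1 | step 6 | [4-methoxy-2,6-bis(methoxymethoxy)phenyl]boronic acid | OB(O)c1c(OCOC)cc(OC)cc1OCOC
F2 | step 11 | 1-[4-methoxy-2-(methoxymethoxy)phenyl]ethan-1-one | CC(=O)c1ccc(OC)cc1OCOC
F3 | step 11 | (E)-1-[4-methoxy-2-(methoxymethoxy)phenyl]-3-{4-methoxy-3-[4-methoxy-2,6-bis(methoxymethoxy)phenyl]phenyl}prop-2-en-1-one | COCOc1cc(OC)ccc1C(=O)/C=C/c1ccc(OC)c(-c2c(OCOC)cc(OC)cc2OCOC)c1
F4 | step 11 | racemic trans-[4-methoxy-2-(methoxymethoxy)phenyl](3-{4-methoxy-3-[4-methoxy-2,6-bis(methoxymethoxy)phenyl]phenyl}oxiran-2-yl)methanone (one enantiomer drawn) | COCOc1cc(OC)ccc1C(=O)[C@H]1O[C@@H]1c1ccc(OC)c(-c2c(OCOC)cc(OC)cc2OCOC)c1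
F5 | step 11 | racemic 3-[4-methoxy-2-(methoxymethoxy)phenyl]-2-{4-methoxy-3-[4-methoxy-2,6-bis(methoxymethoxy)phenyl]phenyl}-3-oxopropanal | COCOc1cc(OC)ccc1C(=O)C(C=O)c1ccc(OC)c(-c2c(OCOC)cc(OC)cc2OCOC)c1
F6 | step 4 | racemic 3,3-dimethoxy-2-[4-methoxy-2,6-bis(methoxymethoxy)phenyl]butan-2-ol | CC(O)(c1c(OCOC)cc(OC)cc1OCOC)C(C)(OC)OC
F7 | step 4 | 2-(3,3-dimethoxybut-1-en-2-yl)-5-methoxy-1,3-bis(methoxymethoxy)benzene | C=C(c1c(OCOC)cc(OC)cc1OCOC)C(C)(OC)OC
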